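**Retrosynthetic overview**
1. Teferin ⇒ jaeschkeanadiol + phenol-protected vanillic acid (C6–O acyl bond); C4 carbinol ⇒ C4 ketone + isopropyl nucleophile; C5–H and C6–OH ⇒ syn hydroboration of C5=C6; C8=C9 ⇒ enol triflate of a C9 ketone.
2. Feature the strategy rests on: the quaternary ring-fusion carbon C1 and its bond to C10 of the seven-membered ring. With C9 as a ketone and C5=C6 as an olefin, C1–C10 is the sigma bond of a γ,δ-unsaturated ketone, i.e. the [3,3] retron of the allyl vinyl ether C10=C9–O–C6–C5=C1.
3. Key disconnection: Claisen ring expansion of a 2-methylidene-5-(cyclopent-1-enyl)oxolane; the C6 carbinol configuration (set by CBS reduction) is relayed to C1.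
4. Oxolane ⇒ γ-lactone (methylenation) ⇒ γ-keto ester ⇒ 2-lithiated 3-methylcyclopentenone ketal + a regiodefined Weinreb amide of a methylsuccinate half-ester.
5. Ring order: the five-membered carbocycle is bought; the oxolane is a temporary ring (lactonisation); the seven-membered carbocycle is formed last, by the ring expansion.

Key step: step 7

Remark on numbering: daucane locants are used for all bicyclic compounds and, by anticipation, for their precursors. C1 is the quaternary fusion carbon with the angular methyl; C2 and C3 are the CH2 groups of the five-membered ring; C4 carries OH and isopropyl; C5 is the fusion CH; C6 carries the ester oxygen; C7 and C10 are the CH2 groups of the seven-membered ring; C8 (methyl-bearing) and C9 form the ring olefin.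

Assumption: the methyl-bearing C8 centre is carried as a mixture of epimers from compound 8 to compound 15, because it becomes sp2 in step 8.

Step 1
Reactants: 1 3-methylcyclopent-2-en-1-one
Product: 3 2-bromo-3-methylcyclopent-2-en-1-one, via dibromo ketone 2 (not isolated)
Conditions: Br2, CH2Cl2, 0 °C; then Et3N, 0 °C → rt
Reagents that add atoms: bromine, BrBr
Why: Bromine adds across the enone and triethylamine removes HBr (acidic C–H next to the carbonyl, tertiary bromide leaves), giving the α-bromo enone by bromination–dehydrobromination.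

Step 2
Reactants: 3 2-bromo-3-methylcyclopent-2-en-1-one
Product: 4 6-bromo-7-methyl-1,4-dioxaspiro[4.4]non-6-ene
Conditions: HOCH2CH2OH, p-TsOH (cat.), PhH, reflux, azeotropic removal of water
Reagents that add atoms: ethylene glycol, OCCO
Why: Acid-catalysed ketalisation driven by water removal; the vinylic bromide keeps the double bond from migrating out of conjugation with the ketal carbon.

Step 3
Reactants: 5 methyl propanoate; 6 2-bromo-N-methoxy-N-methylacetamide
Product: 8 methyl 4-[methoxy(methyl)amino]-2-methyl-4-oxobutanoate (racemic), via lithium ester enolate 7 (not isolated)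
Conditions: LiN(iPr)2, THF, −78 °C; then 6, DMPU, −78 → −20 °C
Reagents that add atoms: none
Why: SN2 alkylation of a lithium ester enolate by the α-bromo amide fixes the succinate regiochemistry (amide carbonyl on the CH2 side, ester on the CH(CH3) side), which opening of an unsymmetrical anhydride would not guarantee; the new centre (later C8) is racemic and inconsequential.

Step 4
Reactants: 4 6-bromo-7-methyl-1,4-dioxaspiro[4.4]non-6-ene; 8 methyl 4-[methoxy(methyl)amino]-2-methyl-4-oxobutanoate
Product: 11 methyl 2-methyl-4-(7-methyl-1,4-dioxaspiro[4.4]non-6-en-6-yl)-4-oxobutanoate, via vinyllithium 9 (not isolated), via lithium hemiaminal 10 (not isolated)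
Conditions: n-BuLi, THF, −78 °C; then 8, −78 °C; aq. NH4Cl
Reagents that add atoms: none
Why: Bromine–lithium exchange gives the C5 vinyllithium, which should acylate at the N-methoxy-N-methylamide (Weinreb ketone synthesis, the chelated adduct preventing over-addition) faster than at the α-branched methyl ester, forming the C5–C6 bond.

Step 5
Reactants: 11 methyl 2-methyl-4-(7-methyl-1,4-dioxaspiro[4.4]non-6-en-6-yl)-4-oxobutanoate
Product: 13 (5S)-3-methyl-5-(7-methyl-1,4-dioxaspiro[4.4]non-6-en-6-yl)oxolan-2-one (C3 epimers), via hydroxy ester 12 (not isolated)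
Conditions: (R)-2-methyl-CBS-oxazaborolidine (0.3 equiv), BH3·SMe2, THF, −30 °C; MeOH; then DBU (cat.), PhMe, 50 °C
Reagents that add atoms: none
Why: Corey–Bakshi–Shibata reduction, in which the ketone binds the catalyst boron anti to its bulkier, fully substituted cyclopentenyl group, so the (R)-catalyst should give the (S)-carbinol at C6 (the mirror of the sense in which the (S)-catalyst gives (R)-1-phenylethanol); the γ-hydroxy ester then lactonises under mild base, which spares the ketal and the ionisable allylic C6–O bond.

Step 6
Reactants: 13 (5S)-3-methyl-5-(7-methyl-1,4-dioxaspiro[4.4]non-6-en-6-yl)oxolan-2-one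
Product: 14 (5S)-3-methyl-2-methylidene-5-(7-methyl-1,4-dioxaspiro[4.4]non-6-en-6-yl)oxolane (C3 epimers)
Conditions: Cp2TiMe2, PhMe, 70 °C, dark; filtration through basic alumina
Reagents that add atoms: dimethyltitanocene Cp2TiMe2, C[Ti](C)(C1C=CC=C1)C1C=CC=C1
Why: Petasis methylenation, in which Cp2TiMe2 loses methane to a titanium methylidene that converts the lactone carbonyl into the exocyclic enol ether by [2+2] addition and cycloreversion, under non-acidic conditions that keep the C9=C10 double bond exocyclic.

Step 7
Reactants: 14 (5S)-3-methyl-2-methylidene-5-(7-methyl-1,4-dioxaspiro[4.4]non-6-en-6-yl)oxolane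
Product: 15 (1R)-4,4-ethylenedioxy-1,8-dimethylbicyclo[5.3.0]dec-5-en-9-one (daucane locants; C8 epimers)
Conditions: o-xylene (degassed, 0.02 M), Et3N (5 mol %), sealed base-washed tube, 175 °C
Reagents that add atoms: none
Why: Heating the allyl vinyl ether C10=C9–O–C6–C5=C1 should trigger a concerted [3,3]-sigmatropic (Claisen) shift in which C10 bonds to C1 while the C6–O bond breaks, so that C9 emerges as a ketone and C5=C6 as the new ring olefin. The closest known reaction type is the thermal Claisen ring expansion of 2-methylidene-5-vinyloxolanes to cyclohept-4-enones, cycloalkenyl cases included. The seven-membered carbocycle (C1, C5, C6, C7, C8, C9, C10) is closed not by cyclisation of a chain but by two-carbon ring expansion of the oxolane, through a boat-like six-centre transition state enforced by the C7–C8 bridge. The only stereocentre created, quaternary C1, is controlled by the C6 carbinol centre: bond formation and cleavage are suprafacial on the cyclopentene, and because the new C5=C6 bond must be cis inside the ring only the rotamer with C7 syn to C1 can react, so (6S) maps onto (1R). The step needs the [3,3] path to win over C6–O ionisation and over migration of the exocyclic double bond into the oxolane, which the non-polar, amine-buffered medium and base-washed glass should secure; the tetrasubstituted terminus is acceptable because Claisen shifts are a standard way to build quaternary carbon.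

Step 8
Reactants: 15 (1R)-4,4-ethylenedioxy-1,8-dimethylbicyclo[5.3.0]dec-5-en-9-one
Product: 17 (1R)-4,4-ethylenedioxy-1,8-dimethyl-9-(trimethylsilyloxy)bicyclo[5.3.0]deca-5,8-diene (daucane locants), via magnesium enolate 16 (not isolated)
Conditions: iPr2NMgBr, Et2O, rt; then TMSCl, Et3N, HMPA, rt
Reagents that add atoms: chlorotrimethylsilane, C[Si](C)(C)Cl
Why: Equilibrating (thermodynamic) enolisation with the magnesium amide should favour the more substituted C8=C9 enolate over the C9=C10 one (C10 is a neopentyl CH2), and O-silylation traps that regiochemistry; the C8 stereocentre disappears here.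

Step 9
Reactants: 17 (1R)-4,4-ethylenedioxy-1,8-dimethyl-9-(trimethylsilyloxy)bicyclo[5.3.0]deca-5,8-diene
Product: 19 (1R)-4,4-ethylenedioxy-1,8-dimethylbicyclo[5.3.0]deca-5,8-dien-9-yl trifluoromethanesulfonate (daucane locants), via lithium enolate 18 (not isolated)
Conditions: MeLi, THF, 0 °C; then PhNTf2, −78 °C → rt
Reagents that add atoms: N-phenylbis(trifluoromethanesulfonimide), O=S(=O)(N(c1ccccc1)S(=O)(=O)C(F)(F)F)C(F)(F)F
Why: Methyllithium cleaves the O–Si bond to release the regiodefined lithium enolate without equilibration, and O-sulfonylation by PhNTf2 gives the enol triflate, which both fixes the future C8=C9 position and masks that olefin for step 10.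

Step 10
Reactants: 19 (1R)-4,4-ethylenedioxy-1,8-dimethylbicyclo[5.3.0]deca-5,8-dien-9-yl trifluoromethanesulfonate
Product: 21 (1R,5S,6S)-4,4-ethylenedioxy-6-hydroxy-1,8-dimethylbicyclo[5.3.0]dec-8-en-9-yl trifluoromethanesulfonate (daucane locants), via alkylborane 20 (not isolated)
Conditions: BH3·THF, THF, 0 °C → rt; then 30% H2O2, aq. NaOAc, 0 °C → rt
Reagents that add atoms: hydrogen peroxide, OO
Why: Hydroboration–oxidation, with boron at the less substituted C6 and hydrogen at C5 in a syn addition from the face opposite the angular C1 methyl, which should stand nearly perpendicular over the other face of C5=C6 in the cyclohepta-1,4-diene conformation (the facial sense known for Δ5-steroids); this sets C5–H and C6–OH both trans to that methyl, the electron-poor tetrasubstituted enol triflate olefin is left alone, and the C–B bond is oxidised with retention.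

Step 11
Reactants: 21 (1R,5S,6S)-4,4-ethylenedioxy-6-hydroxy-1,8-dimethylbicyclo[5.3.0]dec-8-en-9-yl trifluoromethanesulfonate
Product: 22 (1R,5S,6S)-4,4-ethylenedioxy-1,8-dimethylbicyclo[5.3.0]dec-8-en-6-ol (daucane locants)
Conditions: Pd(OAc)2 (cat.), PPh3, HCO2H, Bu3N, DMF, 60 °C
Reagents that add atoms: none
Why: Palladium-catalysed formate reduction of an enol triflate (oxidative addition to zerovalent palladium, formate exchange, decarboxylation to a palladium hydride, reductive elimination) replaces OTf by H with the double bond fixed at C8=C9; the free alcohol and the ketal are inert.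

Step 12
Reactants: 22 (1R,5S,6S)-4,4-ethylenedioxy-1,8-dimethylbicyclo[5.3.0]dec-8-en-6-ol
Product: 23 (1R,5S,6S)-6-hydroxy-1,8-dimethylbicyclo[5.3.0]dec-8-en-4-one (daucane locants)
Conditions: 0.5 M HCl, THF–H2O, 0 °C → rt, short reaction time
Reagents that add atoms: water, O
Why: Acid-catalysed hydrolysis of a cyclopentanone dioxolane, run dilute and cold so that the trans ring fusion alpha to the new ketone is not enolised and the beta-hydroxyl is not eliminated.

Step 13
Reactants: 23 (1R,5S,6S)-6-hydroxy-1,8-dimethylbicyclo[5.3.0]dec-8-en-4-one; 24 2-bromopropane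
Product: 27 jaeschkeanadiol [(1R,4R,5S,6S)-dauc-8-ene-4,6-diol], via isopropylmagnesium bromide 25 (not isolated), via isopropylcerium dichloride 26 (not isolated)
Conditions: 24, Mg, THF; CeCl3 (anhydrous), THF, −78 °C; then 23 (reagent in excess), −78 → −40 °C; aq. NH4Cl
Reagents that add atoms: none
Why: Grignard formation, transmetalation to the weakly basic organocerium and 1,2-addition, in which the first equivalent deprotonates the C6 hydroxyl and the isopropyl group should enter C4 from the face of H5, anti to both the C5–C6 bond on the adjacent carbon and the angular methyl, placing the C4 hydroxyl cis to that methyl as in the target.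

Step 14
Reactants: 28 vanillic acid
Product: 30 4-(tert-butyldimethylsilyloxy)-3-methoxybenzoic acid, via bis-silyl derivative 29 (not isolated)
Conditions: TBSCl, imidazole, DMF, rt; then AcOH–THF–H2O, rt
Reagents that add atoms: tert-butyldimethylsilyl chloride, CC(C)(C)[Si](C)(C)Cl
Why: Silylation of both acidic OH groups followed by selective hydrolysis of the labile silyl ester leaves the phenol masked, so that it cannot be acylated in step 15.

Step 15
Reactants: 27 jaeschkeanadiol; 30 4-(tert-butyldimethylsilyloxy)-3-methoxybenzoic acid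
Product: 31 jaeschkeanadiol 6-O-[4-(tert-butyldimethylsilyloxy)-3-methoxybenzoate]
Conditions: DCC, DMAP, CH2Cl2, rt
Reagents that add atoms: none
Why: Steglich esterification should acylate only the secondary C6 hydroxyl, the tertiary C4 hydroxyl being too hindered, and C6 keeps its configuration because its C–O bond is not broken.

Step 16
Reactants: 31 jaeschkeanadiol 6-O-[4-(tert-butyldimethylsilyloxy)-3-methoxybenzoate]
Product: 32 teferin
Conditions: Bu4NF, AcOH, THF, 0 °C
Reagents that add atoms: none
Why: Fluoride-mediated desilylation cleaves the aryl silyl ether far faster than it can affect the hindered benzoate, and acetic acid buffering prevents phenoxide-mediated acyl transfer.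

**Compound list**
1 | 3-methylcyclopent-2-en-1-one | CC1=CC(=O)CC1 | starting material
2 | 2,3-dibromo-3-methylcyclopentan-1-one (formed in the flask) | CC1(Br)CCC(=O)C1Br | intermediate
3 | 2-bromo-3-methylcyclopent-2-en-1-one | CC1=C(Br)C(=O)CC1 | intermediate
4 | 6-bromo-7-methyl-1,4-dioxaspiro[4.4]non-6-ene | CC1=C(Br)C2(CC1)OCCO2 | intermediate
5 | methyl propanoate | CCC(=O)OC | starting material
6 | 2-bromo-N-methoxy-N-methylacetamide | CON(C)C(=O)CBr | starting material
7 | lithium enolate of methyl propanoate (formed in the flask) | CC=C(OC)O[Li] | intermediate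
8 | methyl 4-[methoxy(methyl)amino]-2-methyl-4-oxobutanoate (racemic) | COC(=O)C(C)CC(=O)N(C)OC | intermediate
9 | 6-lithio-7-methyl-1,4-dioxaspiro[4.4]non-6-ene (formed in the flask) | CC1=C([Li])C2(CC1)OCCO2 | intermediate
10 | lithium hemiaminal adduct of 9 and 8 (formed in the flask) | COC(=O)C(C)CC(O[Li])(N(C)OC)C1=C(C)CCC12OCCO2 | intermediate
11 | methyl 2-methyl-4-(7-methyl-1,4-dioxaspiro[4.4]non-6-en-6-yl)-4-oxobutanoate | COC(=O)C(C)CC(=O)C1=C(C)CCC12OCCO2 | intermediate
12 | methyl (4S)-4-hydroxy-2-methyl-4-(7-methyl-1,4-dioxaspiro[4.4]non-6-en-6-yl)butanoate (formed in the flask) | O[C@H](C1=C(C)CCC12OCCO2)CC(C)C(=O)OC | intermediate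
13 | (5S)-3-methyl-5-(7-methyl-1,4-dioxaspiro[4.4]non-6-en-6-yl)oxolan-2-one, C3 epimers | O=C1O[C@H](C2=C(C)CCC23OCCO3)CC1C | intermediate
14 | (5S)-3-methyl-2-methylidene-5-(7-methyl-1,4-dioxaspiro[4.4]non-6-en-6-yl)oxolane, C3 epimers (key-step precursor) | C=C1O[C@H](C2=C(C)CCC23OCCO3)CC1C | intermediate
15 | (1R)-4,4-ethylenedioxy-1,8-dimethylbicyclo[5.3.0]dec-5-en-9-one, daucane locants, C8 epimers (key-step product) | CC1CC=C2C3(OCCO3)CC[C@]2(C)CC1=O | intermediate
16 | bromomagnesium C8=C9 enolate of 15 (formed in the flask) | CC1=C(O[Mg]Br)C[C@@]2(C)CCC3(OCCO3)C2=CC1 | intermediate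
17 | (1R)-4,4-ethylenedioxy-1,8-dimethyl-9-(trimethylsilyloxy)bicyclo[5.3.0]deca-5,8-diene, daucane locants | CC1=C(O[Si](C)(C)C)C[C@@]2(C)CCC3(OCCO3)C2=CC1 | intermediate
18 | lithium C8=C9 enolate (formed in the flask) | CC1=C(O[Li])C[C@@]2(C)CCC3(OCCO3)C2=CC1 | intermediate
19 | (1R)-4,4-ethylenedioxy-1,8-dimethylbicyclo[5.3.0]deca-5,8-dien-9-yl trifluoromethanesulfonate, daucane locants | CC1=C(OS(=O)(=O)C(F)(F)F)C[C@@]2(C)CCC3(OCCO3)C2=CC1 | intermediate
20 | C6 alkylborane, boron and H5 on the face opposite the angular methyl (formed in the flask) | B[C@H]1CC(C)=C(OS(=O)(=O)C(F)(F)F)C[C@@]2(C)CCC3(OCCO3)[C@H]12 | intermediate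
21 | (1R,5S,6S)-4,4-ethylenedioxy-6-hydroxy-1,8-dimethylbicyclo[5.3.0]dec-8-en-9-yl trifluoromethanesulfonate, daucane locants | O[C@H]1CC(C)=C(OS(=O)(=O)C(F)(F)F)C[C@@]2(C)CCC3(OCCO3)[C@H]12 | intermediate
22 | (1R,5S,6S)-4,4-ethylenedioxy-1,8-dimethylbicyclo[5.3.0]dec-8-en-6-ol, daucane locants | O[C@H]1CC(C)=CC[C@@]2(C)CCC3(OCCO3)[C@H]12 | intermediate
23 | (1R,5S,6S)-6-hydroxy-1,8-dimethylbicyclo[5.3.0]dec-8-en-4-one, daucane locants | O[C@H]1CC(C)=CC[C@@]2(C)CCC(=O)[C@H]12 | intermediate
24 | 2-bromopropane | CC(C)Br | starting material
25 | isopropylmagnesium bromide (formed in the flask) | CC(C)[Mg]Br | intermediate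
26 | isopropylcerium dichloride (formed in the flask) | CC(C)[Ce](Cl)Cl | intermediate
27 | jaeschkeanadiol, (1R,4R,5S,6S)-dauc-8-ene-4,6-diol | O[C@H]1CC(C)=CC[C@@]2(C)CC[C@@](O)(C(C)C)[C@H]12 | intermediate
28 | vanillic acid | COc1cc(C(=O)O)ccc1O | starting material
29 | tert-butyldimethylsilyl 4-(tert-butyldimethylsilyloxy)-3-methoxybenzoate (formed in the flask) | COc1cc(C(=O)O[Si](C)(C)C(C)(C)C)ccc1O[Si](C)(C)C(C)(C)C | intermediate
30 | 4-(tert-butyldimethylsilyloxy)-3-methoxybenzoic acid | COc1cc(C(=O)O)ccc1O[Si](C)(C)C(C)(C)C | intermediate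
31 | jaeschkeanadiol 6-O-[4-(tert-butyldimethylsilyloxy)-3-methoxybenzoate] | COc1cc(C(=O)O[C@H]2CC(C)=CC[C@@]3(C)CC[C@@](O)(C(C)C)[C@H]23)ccc1O[Si](C)(C)C(C)(C)C | intermediate
32 | teferin (jaeschkeanadiol 6-O-vanillate) | COc1cc(C(=O)O[C@H]2CC(C)=CC[C@@]3(C)CC[C@@](O)(C(C)C)[C@H]23)ccc1O | target

**Step count**
Total: 16 steps. Longest linear sequence: 14 steps (steps 1, 2, 4–13, 15, 16); steps 3 and 14 are side branches.

**Steps most likely to fail**

1. Step 7 (Claisen ring expansion). What may go wrong: trace-acid migration of the exocyclic double bond into the oxolane, giving a dihydrofuran that cannot rearrange, or C6–O ionisation and decomposition at the temperature the congested tetrasubstituted terminus demands. Fallback, setting out from 14 and returning at 15: 14 is treated with iBu3Al in CH2Cl2 (−78 °C → rt). Aluminium coordination to the ether oxygen weakens C6–O and should drive the same C10–C1 bond formation at low temperature within a tight ion pair. The ketone so formed is reduced in the flask by β-hydride transfer from an isobutyl group, giving the cyclohept-4-enol F1 (C9 carbinol, epimers). Dess–Martin oxidation with NaHCO3 buffering then returns ketone 15.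

2. Step 10 (hydroboration). What may go wrong: borane approach from the methyl-bearing face (cis ring fusion and 6-epi alcohol), or sluggish addition to the olefin flanked by two quaternary carbons. Fallback, setting out from 19 and returning at 27; here the oxygen is delivered under hydroxyl direction instead:
   - Formate reduction of 19 (Pd(OAc)2, PPh3, HCO2H, Bu3N) gives the diene ketal F2.
   - Dilute HCl in THF gives the conjugated dienone F3.
   - iPrCeCl2 adds 1,2, anti to the axial C1 methyl, to give the tertiary allylic alcohol F4.
   - VO(acac)2/tBuOOH epoxidises C5=C6 on the face of the C4 hydroxyl (the isolated C8=C9 olefin is not addressed) to give the syn epoxy alcohol F5.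
   - Cp2TiCl (trivalent titanium, from Cp2TiCl2 and Zn), with water as hydrogen-atom source so that radical reduction outruns β-elimination, opens the oxirane to the tertiary C5 radical and gives the 6-epi diol F6.
   - Dess–Martin oxidation gives the hydroxy ketone F7. C5 is now alpha to a carbonyl and, if needed, can be brought with a mild amine base to the trans-fused isomer in which C6 is anti to the isopropyl group.
   - Me4NBH(OAc)3 delivers hydride internally from the C4 alkoxyborohydride to give the 1,3-anti diol 27.

3. Step 8 (regioselective enolisation). What may go wrong: enolisation toward C10 instead of C8, which would end in the C9=C10 olefin. Fallback, setting out from 15 and returning at 19: dehydrogenation of 15 with IBX (DMSO/PhMe, 70 °C) can only occur toward C7, because C1 carries no hydrogen, and gives the 2,4-dienone F8. LiBH(sBu)3 at −78 °C should add hydride 1,4 at C7 (the 1,6 position C5 is fully substituted) and so generate the C8=C9 enolate regiospecifically. Trapping in the same flask with PhNTf2 gives triflate 19.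

**Further compounds**
F1 | step 7 | (1R)-4,4-ethylenedioxy-1,8-dimethylbicyclo[5.3.0]dec-5-en-9-ol, daucane locants, C8 and C9 epimers | CC1CC=C2C3(OCCO3)CC[C@]2(C)CC1O
F2 | step 10 | (1R)-4,4-ethylenedioxy-1,8-dimethylbicyclo[5.3.0]deca-5,8-diene, daucane locants | CC1=CC[C@@]2(C)CCC3(OCCO3)C2=CC1
F3 | step 10 | (1R)-1,8-dimethylbicyclo[5.3.0]deca-5,8-dien-4-one, daucane locants | CC1=CC[C@@]2(C)CCC(=O)C2=CC1
F4 | step 10 | (1R,4R)-dauca-5,8-dien-4-ol | CC1=CC[C@@]2(C)CC[C@@](O)(C(C)C)C2=CC1
F5 | step 10 | 5,6-epoxydauc-8-en-4-ol, oxirane oxygen syn to the C4 hydroxyl and the angular methyl | CC1=CC[C@@]2(C)CC[C@@](O)(C(C)C)[C@]23O[C@@H]3C1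
F6 | step 10 | 6-epi-jaeschkeanadiol (trans ring fusion, C6 hydroxyl syn to the C4 hydroxyl) | O[C@@H]1CC(C)=CC[C@@]2(C)CC[C@@](O)(C(C)C)[C@H]12
F7 | step 10 | 4-hydroxydauc-8-en-6-one, trans-fused | O=C1CC(C)=CC[C@@]2(C)CC[C@@](O)(C(C)C)[C@H]12
F8 | step 8 | (1R)-4,4-ethylenedioxy-1,8-dimethylbicyclo[5.3.0]deca-5,7-dien-9-one, daucane locants | CC1=CC=C2C3(OCCO3)CC[C@]2(C)CC1=O
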